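## Retrosynthetic overview

- The last disconnection is the C–C bond between the ring-fusion CH of the cyclohexene ring and the quaternary lactone carbinol carbon, taken together with the lactone C–O bond. The cyclopentane and the γ-lactone close in one reductive cascade onto a preformed decalin (rings A and B).
- Enabling feature: ring B of the precursor carries an oxirane across C1–C8a attached to C2 of a C2=C3 acrylate (C2 bears CO2Me), that is a 2-(methoxycarbonyl)vinyl oxirane, and the C4 side chain holds the methyl ketone carbon five atoms from C3. Two electrons open the strained ring, turn C3 into an allyl nucleophile, move the alkene to C1=C2 and free the C8a alkoxide; the C2 ester traps the new alkoxide.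
- The epoxy diene ester comes from the cross-conjugated dienyl triflate of a 4-substituted octalone (carbonylation, then face-selective epoxidation). The octalone comes from Robinson annulation of cyclohexanone (ring A) with a side-chain enone (ring B), with C4/C4a set by a catalytic syn Michael addition.
- The enone comes from cross-metathesis of a pentenamide with methyl vinyl ketone. Its two contiguous stereocentres come from an auxiliary-controlled Mannich addition to the N-acyliminium ion of N-acetyl-(S)-2-methylpiperidine.
- Ring order: piperidine (purchased), ring A (cyclohexanone), ring B, temporary oxirane, then cyclopentane and lactone together.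

Key step: step 13

Assumption: dimethyldioxirane is used as a freshly prepared acetone solution (from Oxone and acetone), and all bicyclic intermediates are numbered as naphthalenes (ring B: C1–C4, C4a, C8a; ring A: C5–C8).

## Route

Step 1
Reactants: 1 (2S)-2-methylpiperidine
Product: 2 1-[(2S)-2-methylpiperidin-1-yl]ethan-1-one
Conditions: Ac2O, Et3N, DMAP (cat.), CH2Cl2, 0 °C to rt
Reagents that add atoms: acetic anhydride CC(=O)OC(C)=O
Why: N-acylation of the secondary amine by nucleophilic acyl substitution, which leaves the C2 stereocentre untouched.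

Step 2
Reactants: 2 1-[(2S)-2-methylpiperidin-1-yl]ethan-1-one
Product: 3 1-[(6S)-2-methoxy-6-methylpiperidin-1-yl]ethan-1-one (both C2 epimers)
Conditions: anodic oxidation (graphite electrodes, undivided cell, constant current), Et4NOTs, MeOH, 10 °C
Reagents that add atoms: methanol CO
Why: Shono oxidation, in which the amide radical cation loses a proton from the less substituted α-carbon so that methoxide enters at the ring CH2 next to nitrogen and not at the methyl-bearing carbon; the new aminal centre is erased again in step 4.

Step 3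
Reactants: 4 (4S)-4-benzyl-1,3-oxazolidin-2-one; 5 pent-4-enoyl chloride
Product: 7 (4S)-4-benzyl-3-(pent-4-enoyl)-1,3-oxazolidin-2-one, via lithium oxazolidinide 6 (not isolated)
Conditions: n-BuLi, THF, −78 °C; then 5, −78 to 0 °C
Reagents that add atoms: none
Why: N-acylation of the lithiated oxazolidinone auxiliary by the acid chloride.

Step 4
Reactants: 7 (4S)-4-benzyl-3-(pent-4-enoyl)-1,3-oxazolidin-2-one; 3 1-[(6S)-2-methoxy-6-methylpiperidin-1-yl]ethan-1-one
Product: 10 (4S)-3-[(2R)-2-[(2S,6S)-1-acetyl-6-methylpiperidin-2-yl]pent-4-enoyl]-4-benzyl-1,3-oxazolidin-2-one, via chlorotitanium enolate 8 (not isolated), via N-acyliminium ion 9 (not isolated)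
Conditions: TiCl4 (2.2 equiv), i-Pr2NEt (1.1 equiv), CH2Cl2, −78 °C; then 3, −78 to −20 °C
Reagents that add atoms: none
Why: Mannich-type addition of a chelated (Z)-chlorotitanium imide enolate to a cyclic N-acyliminium ion, in which the enolate reacts on the face away from the benzyl group (2R at the exocyclic centre) and axial attack through a chair-like transition state on the iminium ion, whose methyl group is pseudoaxial to avoid A(1,3) strain with the N-acetyl group, should place the new substituent cis to that methyl group (2,6-cis piperidine).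

Step 5
Reactants: 10 the Mannich adduct
Product: 11 (2R)-2-[(2S,6S)-1-acetyl-6-methylpiperidin-2-yl]-N-methoxy-N-methylpent-4-enamide
Conditions: MeNH(OMe)·HCl, AlMe3, CH2Cl2, 0 °C to rt; Rochelle salt work-up
Reagents that add atoms: N,O-dimethylhydroxylamine hydrochloride CNOC.Cl
Why: aluminium amide aminolysis of the exocyclic imide carbonyl (Weinreb amide formation) under non-basic conditions that keep the α-stereocentre and return the auxiliary.

Step 6
Reactants: 11 the pentenamide; 12 but-3-en-2-one
Product: 13 (2R,4E)-2-[(2S,6S)-1-acetyl-6-methylpiperidin-2-yl]-N-methoxy-N-methyl-6-oxohept-4-enamide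
Conditions: 12 (3 equiv), RuCl2(H2IMes)(=CH-C6H4-2-O-i-Pr) (second-generation Hoveyda–Grubbs catalyst, 5 mol %), CH2Cl2, 40 °C
Reagents that add atoms: none
Why: olefin cross-metathesis of a terminal alkene with an electron-poor vinyl ketone, which under thermodynamic control should give the (E)-enone.

Step 7
Reactants: 13 the (E)-enone; 14 cyclohexanone
Product: 15 (2R,4R)-2-[(2S,6S)-1-acetyl-6-methylpiperidin-2-yl]-N-methoxy-N-methyl-6-oxo-4-[(1S)-2-oxocyclohexyl]heptanamide
Conditions: 14 (10 equiv), (S)-N-(pyrrolidin-2-ylmethyl)trifluoromethanesulfonamide (20 mol %), PhCO2H (20 mol %), i-PrOH, rt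
Reagents that add atoms: none
Why: enamine-catalysed Michael addition of cyclohexanone to the enone, in which the (S)-pyrrolidine enamine reacts through the synclinal (syn) topology with the enone held by the sulfonamide N–H, which should set the ring α-carbon as S and the new chain centre as R (the arrangement that becomes H-4/H-4a trans) under catalyst control.

Step 8
Reactants: 15 the 1,5-diketone
Product: 17 (2R)-2-[(2S,6S)-1-acetyl-6-methylpiperidin-2-yl]-N-methoxy-N-methyl-3-[(1R,8aS)-3-oxo-1,2,3,5,6,7,8,8a-octahydronaphthalen-1-yl]propanamide, via ketol 16 (not isolated)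
Conditions: KOH (0.3 equiv), MeOH, 0 °C to rt
Reagents that add atoms: none
Why: intramolecular aldol condensation (second stage of the Robinson annulation), in which the methyl ketone enolate adds to the cyclohexanone carbonyl and E1cB dehydration gives the conjugated enone, the former α-centre becoming a γ-position that should not epimerise under these mild conditions.

Step 9
Reactants: 17 the octalone
Product: 19 (4S,4aS)-4-[(2R)-2-[(2S,6S)-1-acetyl-6-methylpiperidin-2-yl]-3-[methoxy(methyl)amino]-3-oxopropyl]-4,4a,5,6,7,8-hexahydronaphthalen-2-yl trifluoromethanesulfonate, via potassium dienolate 18 (not isolated)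
Conditions: KHMDS (1.05 equiv), THF, −78 °C; then PhNTf2, −78 to 0 °C
Reagents that add atoms: N-phenylbis(trifluoromethanesulfonimide) FC(F)(F)S(=O)(=O)N(c1ccccc1)S(=O)(=O)C(F)(F)F
Why: kinetic α′-deprotonation of the enone at C3 gives the cross-conjugated dienolate, which is O-sulfonylated to the 1(8a),2-dienyl triflate, while the far less acidic amide α-protons stay untouched.

Step 10
Reactants: 19 the dienyl triflate
Product: 20 methyl (4R,4aS)-4-[(2R)-2-[(2S,6S)-1-acetyl-6-methylpiperidin-2-yl]-3-[methoxy(methyl)amino]-3-oxopropyl]-4,4a,5,6,7,8-hexahydronaphthalene-2-carboxylate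
Conditions: Pd(OAc)2 (5 mol %), PPh3 (10 mol %), CO (1 atm), MeOH, Et3N, DMF, 50 °C
Reagents that add atoms: carbon monoxide [C-]#[O+]; methanol CO
Why: palladium-catalysed alkoxycarbonylation of an alkenyl triflate (oxidative addition, CO insertion, methanolysis), which keeps the position of both diene double bonds.

Step 11
Reactants: 20 the diene ester Weinreb amide
Product: 22 methyl (4R,4aS)-4-[(2R)-2-[(2S,6S)-1-acetyl-6-methylpiperidin-2-yl]-3-oxobutyl]-4,4a,5,6,7,8-hexahydronaphthalene-2-carboxylate, via magnesium hemiaminal chelate 21 (not isolated)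
Conditions: MeMgBr (2 equiv), THF, −40 to −10 °C; then sat. aq NH4Cl
Reagents that add atoms: methylmagnesium bromide C[Mg]Br
Why: Weinreb ketone synthesis, in which the five-membered magnesium chelate stops at mono-addition and releases the ketone only on quench (so the α-centre is never exposed to base as a ketone), while the hindered cross-conjugated dienoate and the tertiary acetamide should be much less reactive at this temperature.

Step 12
Reactants: 22 the keto diene ester
Product: 23 methyl (1R,4R,4aS,8aS)-4-[(2R)-2-[(2S,6S)-1-acetyl-6-methylpiperidin-2-yl]-3-oxobutyl]-1,8a-epoxy-1,4,4a,5,6,7,8,8a-octahydronaphthalene-2-carboxylate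
Conditions: dimethyldioxirane (1.1 equiv, acetone solution), CH2Cl2, −20 to 0 °C
Reagents that add atoms: dimethyldioxirane CC1(C)OO1
Why: electrophilic epoxidation of the only electron-rich double bond (C1=C8a; C2=C3 is an acrylate), with oxygen expected on the face opposite the axial H-4a (axial attack on the exocyclic alkene of chair ring A), which sets C1 and C8a, the neutral oxidant sparing the ketone and the acid-sensitive vinyl oxirane.

Step 13
Reactants: 23 the epoxy keto ester
Product: 26 CNP0529632.1, via allylsamarium 24 (not isolated), via samarium alkoxide 25 (not isolated)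
Conditions: SmI2 (2.2 equiv, 0.1 M in THF), THF, −78 °C to rt; then sat. aq NH4Cl
Reagents that add atoms: none
Why: Proposed new method: two single-electron transfers from SmI2 to the 2-(methoxycarbonyl)vinyl oxirane should cleave the allylic C1–O bond with release of ring strain, giving the C8a samarium alkoxide and a configurationally labile allylsamarium delocalised over C1–C2–C3 whose C3 terminus adds to the tethered ketone through a six-membered chair-like transition state (metal on C1, carbonyl oxygen on the metal), the double bond moving to C1=C2 and the new tertiary alkoxide then acylating on the C2 ester. The closest known reactions are the SmI2 reduction of vinyl oxiranes to allylsamarium species and their coupling with ketones to 2-ene-1,5-diols, intramolecular samarium Barbier cyclisations, and Barbier reactions of 2-(halomethyl)acrylates with ketones that end in α-alkylidene γ-lactones, whereas the combination on a cyclic 2-carboxy vinyl oxirane with an internal ketone is new. The cyclopentane closes by 5-exo-trig attack of the allyl terminus on the ketone carbonyl and the lactone by 5-exo-trig attack of the alkoxide on the ester carbonyl. The new CH stereocentre (C3) is set by the three-atom tether, which only allows cis fusion on the face of ring B that carries the C4 substituent, the quaternary carbinol centre is set by the cyclic transition state, in which the ketone oxygen must point under ring B toward the metal and the methyl group outward (only this epimer can lactonise), and the C8a hydroxyl keeps the oxirane configuration. The step needs regioselectivity for C3 over C1 (C1 attack would give a strained bridged seven-membered ring) and chemoselectivity for the vinyl oxirane over the dialkyl ketone, the amide and the product enoate, which SmI2 in THF without HMPA at low temperature and only two equivalents should secure, and the C8a alkoxide cannot lactonise because it lies trans to the ester across C1=C2. Should the ketone be reduced first, the ketyl would add to the acrylate terminus C3 and the resulting samarium enolate would expel the oxirane oxygen, so both pathways converge on the same product.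

## Compound list

1 | (2S)-2-methylpiperidine | C[C@H]1CCCCN1 | starting material
2 | 1-[(2S)-2-methylpiperidin-1-yl]ethan-1-one | CC(=O)N1[C@@H](C)CCCC1 | intermediate
3 | 1-[(6S)-2-methoxy-6-methylpiperidin-1-yl]ethan-1-one (C2 epimers) | CC(=O)N1[C@@H](C)CCCC1OC | intermediate
4 | (4S)-4-benzyl-1,3-oxazolidin-2-one | O=C1N[C@@H](Cc2ccccc2)CO1 | starting material
5 | pent-4-enoyl chloride | C=CCCC(=O)Cl | starting material
6 | lithium (4S)-4-benzyl-2-oxo-1,3-oxazolidin-3-ide | [Li+].O=C1[N-][C@@H](Cc2ccccc2)CO1 | intermediate (not isolated)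
7 | (4S)-4-benzyl-3-(pent-4-enoyl)-1,3-oxazolidin-2-one | C=CCCC(=O)N1[C@@H](Cc2ccccc2)COC1=O | intermediate
8 | trichlorotitanium (Z)-enolate of 7 | C=CC/C=C(\O[Ti](Cl)(Cl)Cl)N1[C@@H](Cc2ccccc2)COC1=O | intermediate (not isolated)
9 | (2S)-1-acetyl-2-methyl-2,3,4,5-tetrahydropyridin-1-ium (N-acyliminium ion) | CC(=O)[N+]1=CCCC[C@@H]1C | intermediate (not isolated)
10 | (4S)-3-[(2R)-2-[(2S,6S)-1-acetyl-6-methylpiperidin-2-yl]pent-4-enoyl]-4-benzyl-1,3-oxazolidin-2-one | CC(=O)N1[C@@H](C)CCC[C@H]1[C@H](C(=O)N1[C@@H](Cc2ccccc2)COC1=O)CC=C | intermediate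
11 | (2R)-2-[(2S,6S)-1-acetyl-6-methylpiperidin-2-yl]-N-methoxy-N-methylpent-4-enamide | CC(=O)N1[C@@H](C)CCC[C@H]1[C@H](C(=O)N(C)OC)CC=C | intermediate
12 | but-3-en-2-one | C=CC(C)=O | starting material
13 | (2R,4E)-2-[(2S,6S)-1-acetyl-6-methylpiperidin-2-yl]-N-methoxy-N-methyl-6-oxohept-4-enamide | CC(=O)N1[C@@H](C)CCC[C@H]1[C@H](C(=O)N(C)OC)C/C=C/C(C)=O | intermediate
14 | cyclohexanone | O=C1CCCCC1 | starting material
15 | (2R,4R)-2-[(2S,6S)-1-acetyl-6-methylpiperidin-2-yl]-N-methoxy-N-methyl-6-oxo-4-[(1S)-2-oxocyclohexyl]heptanamide | CC(=O)N1[C@@H](C)CCC[C@H]1[C@H](C(=O)N(C)OC)C[C@@H]([C@@H]1CCCCC1=O)CC(C)=O | intermediate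
16 | (2R)-2-[(2S,6S)-1-acetyl-6-methylpiperidin-2-yl]-3-[(1R,8aS)-4a-hydroxy-3-oxodecahydronaphthalen-1-yl]-N-methoxy-N-methylpropanamide (ketol, C4a epimers) | CC(=O)N1[C@@H](C)CCC[C@H]1[C@H](C(=O)N(C)OC)C[C@@H]1CC(=O)CC2(O)CCCC[C@@H]12 | intermediate (not isolated)
17 | (2R)-2-[(2S,6S)-1-acetyl-6-methylpiperidin-2-yl]-N-methoxy-N-methyl-3-[(1R,8aS)-3-oxo-1,2,3,5,6,7,8,8a-octahydronaphthalen-1-yl]propanamide | CC(=O)N1[C@@H](C)CCC[C@H]1[C@H](C(=O)N(C)OC)C[C@@H]1CC(=O)C=C2CCCC[C@@H]12 | intermediate
18 | potassium cross-conjugated dienolate of 17 | CC(=O)N1[C@@H](C)CCC[C@H]1[C@H](C(=O)N(C)OC)C[C@@H]1C=C([O-])C=C2CCCC[C@@H]12.[K+] | intermediate (not isolated)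
19 | (4S,4aS)-4-[(2R)-2-[(2S,6S)-1-acetyl-6-methylpiperidin-2-yl]-3-[methoxy(methyl)amino]-3-oxopropyl]-4,4a,5,6,7,8-hexahydronaphthalen-2-yl trifluoromethanesulfonate | CC(=O)N1[C@@H](C)CCC[C@H]1[C@H](C(=O)N(C)OC)C[C@@H]1C=C(OS(=O)(=O)C(F)(F)F)C=C2CCCC[C@@H]12 | intermediate
20 | methyl (4R,4aS)-4-[(2R)-2-[(2S,6S)-1-acetyl-6-methylpiperidin-2-yl]-3-[methoxy(methyl)amino]-3-oxopropyl]-4,4a,5,6,7,8-hexahydronaphthalene-2-carboxylate | CC(=O)N1[C@@H](C)CCC[C@H]1[C@H](C(=O)N(C)OC)C[C@@H]1C=C(C(=O)OC)C=C2CCCC[C@@H]12 | intermediate
21 | bromomagnesium alkoxide of the tetrahedral methyl adduct of 20 (N,O-chelate) | CC(=O)N1[C@@H](C)CCC[C@H]1[C@H](C(C)(O[Mg]Br)N(C)OC)C[C@@H]1C=C(C(=O)OC)C=C2CCCC[C@@H]12 | intermediate (not isolated)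
22 | methyl (4R,4aS)-4-[(2R)-2-[(2S,6S)-1-acetyl-6-methylpiperidin-2-yl]-3-oxobutyl]-4,4a,5,6,7,8-hexahydronaphthalene-2-carboxylate | CC(=O)N1[C@@H](C)CCC[C@H]1[C@H](C(C)=O)C[C@@H]1C=C(C(=O)OC)C=C2CCCC[C@@H]12 | intermediate
23 | methyl (1R,4R,4aS,8aS)-4-[(2R)-2-[(2S,6S)-1-acetyl-6-methylpiperidin-2-yl]-3-oxobutyl]-1,8a-epoxy-1,4,4a,5,6,7,8,8a-octahydronaphthalene-2-carboxylate (oxirane oxygen trans to H-4a) | CC(=O)N1[C@@H](C)CCC[C@H]1[C@H](C(C)=O)C[C@@H]1C=C(C(=O)OC)[C@H]3O[C@]32CCCC[C@@H]12 | intermediate
24 | allylsamarium from 23 (diiodosamarium on C1, drawn as one η1 form; diiodosamarium alkoxide on C8a) | CC(=O)N1[C@@H](C)CCC[C@H]1[C@H](C(C)=O)C[C@@H]1C=C(C(=O)OC)C([Sm](I)I)[C@]2(O[Sm](I)I)CCCC[C@@H]12 | intermediate (not isolated)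
25 | bis(diiodosamarium) alkoxide of the cyclised dihydroxy methyl ester | CC(=O)N1[C@@H](C)CCC[C@H]1[C@H]1C[C@@H]2[C@H]([C@@]1(C)O[Sm](I)I)C(C(=O)OC)=C[C@]3(O[Sm](I)I)CCCC[C@@H]23 | intermediate (not isolated)
26 | CNP0529632.1: N-acetyl cis-2-methyl-6-substituted piperidine (2S,6S) on the tetracyclic hydroxy lactone (piperidine-bearing cyclopentane carbon R, ring-fusion CH carbons S and S, lactone quaternary carbon R, carbinol carbon S, decalin ring-fusion CH S) | CC(=O)N1[C@@H](C)CCC[C@H]1[C@H]1C[C@@H]2[C@H]3C(=C[C@]4(O)CCCC[C@@H]24)C(=O)O[C@@]13C | target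

## Step count and risks

Total step count: 13. Longest linear sequence: 12 steps (steps 1, 2 and 4–13, from compound 1).

**Step 13 (proposed new method).** The allylsamarium may be protonated, or may lose the C8a oxygen by β-elimination back to the diene, before it reaches the ketone; the product enoate may also be over-reduced. The fallback uses known chemistry and sets out from 23. The oxirane is opened by iodide in the SN2′ sense (LiI, AcOH, THF, 0 °C) to the allylic iodide methyl (4S,4aS,8aS)-4-[(2R)-2-[(2S,6S)-1-acetyl-6-methylpiperidin-2-yl]-3-oxobutyl]-8a-hydroxy-3-iodo-3,4,4a,5,6,7,8,8a-octahydronaphthalene-2-carboxylate F1, a Baylis–Hillman-type halide. Indium powder in THF/H2O at rt should then effect the intramolecular Barbier allylation of the ketone through a configurationally labile allylindium, and catalytic TsOH completes the lactonisation. The fallback comes back to the route at 26.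

**Step 7.** Enamine addition to a β-alkyl enone may be slow and the facial discrimination insufficient, which would give mixtures at C4 and at the cyclohexanone α-carbon. The fallback replaces catalysis by a stoichiometric chiral enamine and sets out from 14. Condensation with (S)-2-(methoxymethyl)pyrrolidine (TsOH cat., benzene, water removal) gives 1-[(2S)-2-(methoxymethyl)pyrrolidin-1-yl]cyclohex-1-ene F2. F2 is added to enone 13 in toluene at −20 °C to rt (Stork enamine Michael addition, expected in the same syn sense), and hydrolysis with aqueous AcOH/NaOAc comes back to the route at 15.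

**Step 12.** Oxygen transfer may show poor facial selectivity, with delivery to the face syn to H-4a prevailing. The fallback inverts the outcome of that preference and sets out from 22. NBS in THF/H2O at 0 °C forms the bromonium ion on the face the electrophile prefers, and water opens it at the tertiary C8a from the opposite face. This gives the bromohydrin methyl (1S,4R,4aS,8aS)-4-[(2R)-2-[(2S,6S)-1-acetyl-6-methylpiperidin-2-yl]-3-oxobutyl]-1-bromo-8a-hydroxy-1,4,4a,5,6,7,8,8a-octahydronaphthalene-2-carboxylate F3. Ag2O in THF at rt closes the oxirane with inversion at C1 under non-basic conditions (no epimerisation next to the ketone) and comes back to the route at 23.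

Further compounds
F1 | step 13 | methyl (4S,4aS,8aS)-4-[(2R)-2-[(2S,6S)-1-acetyl-6-methylpiperidin-2-yl]-3-oxobutyl]-8a-hydroxy-3-iodo-3,4,4a,5,6,7,8,8a-octahydronaphthalene-2-carboxylate (C3 epimers) | CC(=O)N1[C@@H](C)CCC[C@H]1[C@H](C(C)=O)C[C@@H]1C(I)C(C(=O)OC)=C[C@]2(O)CCCC[C@@H]12
F2 | step 7 | 1-[(2S)-2-(methoxymethyl)pyrrolidin-1-yl]cyclohex-1-ene | COC[C@@H]1CCCN1C1=CCCCC1
F3 | step 12 | methyl (1S,4R,4aS,8aS)-4-[(2R)-2-[(2S,6S)-1-acetyl-6-methylpiperidin-2-yl]-3-oxobutyl]-1-bromo-8a-hydroxy-1,4,4a,5,6,7,8,8a-octahydronaphthalene-2-carboxylate | CC(=O)N1[C@@H](C)CCC[C@H]1[C@H](C(C)=O)C[C@@H]1C=C(C(=O)OC)[C@H](Br)[C@]2(O)CCCC[C@@H]12
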